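Ring B is read as a resorcinol monoester: the C2 hydroxyl and the C4 acyloxy group are meta, with CO2Me on C1 and CH3 on C6. This is the pattern that a 3-acyloxy-1,4-enyne and CO give, so ring B is disconnected to an open-chain enyne ester of the protected ring-A acid. In one operation, a rhodium-catalysed carbonylative (5+1) benzannulation moves the ring-A carboxylate from the carbinol carbon to the alkyne carbon (O–C4), inserts CO (C2–C3) and closes C1–C2, so that depside link and arene arise together. The precursor is the bis(methoxymethyl)-protected ring-A ester of racemic methyl (E)-4-hydroxy-3-methylhex-2-en-5-ynoate; the C3 methyl follows by ortho-formylation and reduction.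

Key step: step 7

Remark on the chemistry: ring A is the chlorinated benzoyl ring and ring B the methyl benzoate ring (CO2Me on C1). The target has no stereocentre; the carbinol stereocentre that arises on the way is carried as the racemate and is destroyed in the key step. MOM = methoxymethyl.

Step 1
Reactants: 1 methyl 2,4-dihydroxy-3,6-dimethylbenzoate (methyl atrarate)
Product: 2 methyl 5-chloro-2,4-dihydroxy-3,6-dimethylbenzoate
Conditions: SO2Cl2 (1.05 equiv), Et2O, 0 °C to rt
Reagents that add atoms: sulfuryl chloride, O=S(=O)(Cl)Cl
Why: Electrophilic aromatic chlorination; C5 is the only unsubstituted ring position of 1 and is activated by the ortho 4-OH and the para 2-OH, so one equivalent of SO2Cl2 should chlorinate there and leave the ester alone.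

Step 2
Reactants: 2 methyl 5-chloro-2,4-dihydroxy-3,6-dimethylbenzoate
Product: 3 methyl 5-chloro-2,4-bis(methoxymethoxy)-3,6-dimethylbenzoate
Conditions: NaH (2.5 equiv), MOMCl (2.5 equiv), DMF, 0 °C to rt
Reagents that add atoms: chloromethyl methyl ether, COCCl
Why: Williamson-type O-alkylation of both sodium phenoxides with the reactive α-chloro ether; NaH in DMF breaks the hydrogen bond of the 2-OH to the ester, and the small electrophile should reach both flanked oxygens.

Step 3
Reactants: 3 methyl 5-chloro-2,4-bis(methoxymethoxy)-3,6-dimethylbenzoate
Product: 4 5-chloro-2,4-bis(methoxymethoxy)-3,6-dimethylbenzoic acid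
Conditions: KOH (10 equiv), DMSO–H2O (4:1), 90 °C; then cold aq. HCl to pH 3–4
Reagents that add atoms: potassium hydroxide, [K+].[OH-]
Why: Saponification of a di-ortho-substituted benzoate, for which weakly solvated hydroxide in hot aqueous DMSO is the usual answer; the MOM acetals and the electron-rich aryl chloride are inert to base, and the acidification is stopped early to keep the acetals.

Step 4
Reactants: 5 methyl 3-methylbut-2-enoate
Product: 6 methyl (2E)-3-methyl-4-oxobut-2-enoate
Conditions: SeO2 (1.2 equiv), 1,4-dioxane, reflux
Reagents that add atoms: selenium dioxide, O=[Se]=O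
Why: Riley allylic oxidation (ene reaction, then 2,3-sigmatropic shift) attacks the methyl group trans to the ester, so the aldehyde should form with the (E) geometry, CHO and CO2Me on opposite sides.

Step 5
Reactants: 6 methyl (2E)-3-methyl-4-oxobut-2-enoate; 7 ethynylmagnesium bromide
Product: 8 methyl (2E)-4-hydroxy-3-methylhex-2-en-5-ynoate (racemic)
Conditions: HC≡CMgBr (0.5 M in THF, 1.1 equiv), THF, −78 °C; aq. NH4Cl
Reagents that add atoms: none
Why: Grignard 1,2-addition of the alkynyl nucleophile to the aldehyde, which at −78 °C is far more electrophilic than the ester or the enoate β-position; the new stereocentre C4 forms without control as the racemate, which is acceptable because step 7 erases it, and the (E) geometry keeps the hydroxyl away from the ester so that no lactone can form.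

Step 6
Reactants: 4 5-chloro-2,4-bis(methoxymethoxy)-3,6-dimethylbenzoic acid; 8 methyl (2E)-4-hydroxy-3-methylhex-2-en-5-ynoate (racemic)
Product: 9 methyl (2E)-4-{[5-chloro-2,4-bis(methoxymethoxy)-3,6-dimethylbenzoyl]oxy}-3-methylhex-2-en-5-ynoate (racemic at C4)
Conditions: PPh3 (1.5 equiv), DIAD (1.5 equiv), toluene, 0 °C to rt
Reagents that add atoms: none
Why: Mitsunobu esterification, chosen because the carboxylate of the di-ortho-substituted acid 4 acts as the nucleophile at the activated propargylic carbon of 8, so the shielded acyl carbon is never attacked; inversion at C4 is of no consequence for a racemate, and C4 has no neighbouring sp3 C–H from which elimination could start.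

Step 7
Reactants: 9 methyl (2E)-4-{[5-chloro-2,4-bis(methoxymethoxy)-3,6-dimethylbenzoyl]oxy}-3-methylhex-2-en-5-ynoate (racemic at C4); 10 carbon monoxide
Product: 14 methyl 4-{[5-chloro-2,4-bis(methoxymethoxy)-3,6-dimethylbenzoyl]oxy}-2-hydroxy-6-methylbenzoate, via rhodium vinylcarbene 11 (not isolated), via dienylketene 12 (not isolated), via cyclohexadienone 13 (not isolated)
Conditions: [Rh(CO)2Cl]2 (5 mol %), CO (1–10 bar), ClCH2CH2Cl, 60–80 °C
Reagents that add atoms: none
Why: Monovalent rhodium activates the terminal alkyne of 9, the aroyl carbonyl oxygen adds to the internal alkyne carbon as the old C–O bond at the carbinol carbon breaks (1,2-acyloxy shift, new O–C4 bond), and the rhodium vinylcarbene 11 results with the metal on the former terminal carbon, the future C3. CO inserts into the carbene to give the dienylketene 12 (new C2–C3 bond), ring B closes by a thermal disrotatory 6π electrocyclisation between the ketene carbon and the ester-bearing alkene carbon (new C1–C2 bond) to cyclohexadienone 13, and enolisation of this β-keto ester gives the arene with the new hydroxyl on C2 next to CO2Me. The closest known reaction type is the [Rh(CO)2Cl]2-catalysed (5+1) carbonylative benzannulation of 3-acyloxy-1,4-enynes carrying a terminal alkyne, which delivers resorcinol monoesters; 9 belongs to that substrate class and differs only in its acrylate-type alkene and its di-ortho-substituted aroyl group. No stereocentre is created, since C4 of 9 becomes sp2 and the sp3 carbon of 13 is lost on aromatisation. The step needs the 1,2-shift and not the 1,3-shift to an allenyl ester, which the unsubstituted alkyne terminus and the electron-rich 2,4-dialkoxyaroyl group should secure. It also needs a triene that can close, which the (E)-alkene provides by turning H and not CO2Me towards the ketene carbon.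

Step 8
Reactants: 14 methyl 4-{[5-chloro-2,4-bis(methoxymethoxy)-3,6-dimethylbenzoyl]oxy}-2-hydroxy-6-methylbenzoate
Product: 15 methyl 4-{[5-chloro-2,4-bis(methoxymethoxy)-3,6-dimethylbenzoyl]oxy}-3-formyl-2-hydroxy-6-methylbenzoate
Conditions: MgCl2 (3 equiv), Et3N (6 equiv), (CH2O)n (8 equiv), MeCN, reflux; aq. citric acid
Reagents that add atoms: paraformaldehyde (formaldehyde equivalent), C=O
Why: Magnesium-mediated ortho-formylation of a phenol (Casiraghi–Skattebøl reaction): formaldehyde is delivered inside the magnesium phenoxide to C3, the only free position ortho to the C2 hydroxyl, and a second formaldehyde takes up the hydride (Oppenauer-type redox), while ring A has no free position and the hindered depside ester and the MOM acetals should tolerate Et3N.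

Step 9
Reactants: 15 methyl 4-{[5-chloro-2,4-bis(methoxymethoxy)-3,6-dimethylbenzoyl]oxy}-3-formyl-2-hydroxy-6-methylbenzoate
Product: 17 methyl 4-[(5-chloro-2,4-dihydroxy-3,6-dimethylbenzoyl)oxy]-2-hydroxy-3,6-dimethylbenzoate, via diphenol aldehyde 16 (not isolated)
Conditions: Et3SiH (8 equiv), CF3CO2H–CH2Cl2 (1:1), 0 °C to rt
Reagents that add atoms: none
Why: Ionic hydrogenation of an ortho-hydroxybenzaldehyde: acidolysis of both MOM acetals is expected to give 16 first, Et3SiH then transfers hydride twice to the protonated formyl carbon, whose cationic stages are stabilised by the C2 hydroxyl, and the silane also quenches the methoxymethyl cations before they can alkylate C5, while both esters and the aryl chloride are inert.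

Compound list
1 | methyl 2,4-dihydroxy-3,6-dimethylbenzoate (methyl atrarate) | COC(=O)c1c(C)cc(O)c(C)c1O | starting material
2 | methyl 5-chloro-2,4-dihydroxy-3,6-dimethylbenzoate | COC(=O)c1c(C)c(Cl)c(O)c(C)c1O | intermediate
3 | methyl 5-chloro-2,4-bis(methoxymethoxy)-3,6-dimethylbenzoate | COC(=O)c1c(C)c(Cl)c(OCOC)c(C)c1OCOC | intermediate
4 | 5-chloro-2,4-bis(methoxymethoxy)-3,6-dimethylbenzoic acid | OC(=O)c1c(C)c(Cl)c(OCOC)c(C)c1OCOC | intermediate
5 | methyl 3-methylbut-2-enoate | COC(=O)C=C(C)C | starting material
6 | methyl (2E)-3-methyl-4-oxobut-2-enoate | COC(=O)/C=C(\C)C=O | intermediate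
7 | ethynylmagnesium bromide | C#C[Mg]Br | starting material
8 | methyl (2E)-4-hydroxy-3-methylhex-2-en-5-ynoate, racemic | COC(=O)/C=C(\C)C(O)C#C | intermediate
9 | methyl (2E)-4-{[5-chloro-2,4-bis(methoxymethoxy)-3,6-dimethylbenzoyl]oxy}-3-methylhex-2-en-5-ynoate, racemic at C4 | COC(=O)/C=C(\C)C(C#C)OC(=O)c1c(C)c(Cl)c(OCOC)c(C)c1OCOC | intermediate
10 | carbon monoxide | [C-]#[O+] | starting material
11 | rhodium vinylcarbene, [(2E,4E)-2-{[5-chloro-2,4-bis(methoxymethoxy)-3,6-dimethylbenzoyl]oxy}-6-methoxy-4-methyl-6-oxohexa-2,4-dien-1-ylidene]rhodium, chloride and CO ligands on the metal not drawn, formed in the flask | [Rh]=C/C(OC(=O)c1c(C)c(Cl)c(OCOC)c(C)c1OCOC)=C\C(C)=C\C(=O)OC | intermediate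
12 | dienylketene, methyl (2E,4E)-5-{[5-chloro-2,4-bis(methoxymethoxy)-3,6-dimethylbenzoyl]oxy}-3-methyl-7-oxohepta-2,4,6-trienoate, formed in the flask | O=C=C/C(OC(=O)c1c(C)c(Cl)c(OCOC)c(C)c1OCOC)=C\C(C)=C\C(=O)OC | intermediate
13 | cyclohexadienone, methyl 4-{[5-chloro-2,4-bis(methoxymethoxy)-3,6-dimethylbenzoyl]oxy}-6-methyl-2-oxocyclohexa-3,5-diene-1-carboxylate, racemic, formed in the flask | COC(=O)C1C(C)=CC(OC(=O)c2c(C)c(Cl)c(OCOC)c(C)c2OCOC)=CC1=O | intermediate
14 | methyl 4-{[5-chloro-2,4-bis(methoxymethoxy)-3,6-dimethylbenzoyl]oxy}-2-hydroxy-6-methylbenzoate | COC(=O)c1c(C)cc(OC(=O)c2c(C)c(Cl)c(OCOC)c(C)c2OCOC)cc1O | intermediate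
15 | methyl 4-{[5-chloro-2,4-bis(methoxymethoxy)-3,6-dimethylbenzoyl]oxy}-3-formyl-2-hydroxy-6-methylbenzoate | COC(=O)c1c(C)cc(OC(=O)c2c(C)c(Cl)c(OCOC)c(C)c2OCOC)c(C=O)c1O | intermediate
16 | diphenol aldehyde, methyl 4-[(5-chloro-2,4-dihydroxy-3,6-dimethylbenzoyl)oxy]-3-formyl-2-hydroxy-6-methylbenzoate, formed in the flask | COC(=O)c1c(C)cc(OC(=O)c2c(C)c(Cl)c(O)c(C)c2O)c(C=O)c1O | intermediate
17 | methyl 4-[(5-chloro-2,4-dihydroxy-3,6-dimethylbenzoyl)oxy]-2-hydroxy-3,6-dimethylbenzoate (CNP0106652.0) | COC(=O)c1c(C)cc(OC(=O)c2c(C)c(Cl)c(O)c(C)c2O)c(C)c1O | target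

Total step count: 9 steps.
Longest linear sequence: 7 steps (steps 1, 2, 3, 6, 7, 8, 9, from compound 1); the enyne branch (steps 4 and 5) joins at step 6.

Steps most likely to fail

Step 7 (key step). The acyloxy shift may take the 1,3-course towards an allenyl ester, the terminal alkyne may oligomerise on rhodium, or the bulky, twisted aroyl group may migrate too slowly for carbonylation to compete. Fallback: the depside bond is made by conventional O-acylation of a ready-made ring B instead of by migration. It sets out from acid 4 and phenol 1. A Steglich-type coupling (EDC·HCl, DMAP, CH2Cl2, rt) should acylate the 4-OH of 1, the 2-OH being held in a hydrogen bond to the ester and flanked on both sides, to give methyl 4-{[5-chloro-2,4-bis(methoxymethoxy)-3,6-dimethylbenzoyl]oxy}-2-hydroxy-3,6-dimethylbenzoate F1. HCl in MeOH at rt then exchanges both MOM acetals, and the route is rejoined at target 17.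

Step 8. Electrophilic attack at C3 may be too slow, because the position is flanked on both sides and the ring is deactivated by the ester; on prolonged heating with amine and magnesium alkoxide, slow transacylation at the depside could then take over. Fallback: Rieche formylation, a Friedel–Crafts-type process in place of the magnesium-templated one. It sets out from 14. Cl2CHOCH3 and TiCl4 in CH2Cl2 (−20 °C to rt, then aq. HCl) should formylate C3 under chelation of titanium between the C2 hydroxyl and the ester carbonyl. TiCl4 strips both MOM acetals in the same flask, which is harmless because ring A has no free position, so the product is the diphenol aldehyde 16. The route is rejoined there for the reduction of step 9; no compound outside the list arises (F0).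

Step 6. The bulky carboxylate may attack the oxyphosphonium salt too slowly, so that alkylation of the reduced azodicarboxylate, or attack at the alkyne terminus with transposition, competes. Fallback: the ester is made by acyl transfer and not by substitution at carbon. It sets out from acid 4. Cyanuric fluoride and pyridine (CH2Cl2, −10 °C to rt) should give 5-chloro-2,4-bis(methoxymethoxy)-3,6-dimethylbenzoyl fluoride F2 without the strong acid that an acyl chloride preparation would release onto the MOM acetals. The small fluoride leaving group should allow acylation of alcohol 8 (Et3N, DMAP, CH2Cl2, rt to 40 °C), and the route is rejoined at 9.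

Further compounds
F1 | step 7 | methyl 4-{[5-chloro-2,4-bis(methoxymethoxy)-3,6-dimethylbenzoyl]oxy}-2-hydroxy-3,6-dimethylbenzoate | COC(=O)c1c(C)cc(OC(=O)c2c(C)c(Cl)c(OCOC)c(C)c2OCOC)c(C)c1O
F0 | step 8 | none | none
F2 | step 6 | 5-chloro-2,4-bis(methoxymethoxy)-3,6-dimethylbenzoyl fluoride | O=C(F)c1c(C)c(Cl)c(OCOC)c(C)c1OCOC
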